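The earlier runs and the new flask are calculated from invented constants, noise included.

Count how many times double product can turn over into triple product within the asked time: the count tells a race from a balance. In the proposed steps, substrate takes up coupling partner to give single product, single product takes up a second one to give double product, double product takes up a third reversibly to give triple product, and gas crosses over to supply the partner.

in all of them: gas 200 mM (held)
- autumn: substrate 1.3 M; run made earlier
- Wednesday's: substrate 1.2 M; time 2.0 h
- Sunday's: substrate 2.0 M; time 2.0 h
- Friday's: substrate 3.0 M; time 2.0 h

autumn run (percent of the substrate charged)

| time / min | double product / % | triple product / % |
|---|---|---|
| 2.00 | 2.5 | 0 |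
| 6.00 | 3.8 | 0 |
| 12.0 | 19.5 | 1.2 |
| 15.0 | 26.5 | 3.1 |
| 25.0 | 47.8 | 10.4 |

(each reading ± 1 percentage point)

- at the start none of coupling partner is dissolved
- steps that have been proposed: substrate + coupling partner -> single product; coupling partner + single product -> double product; coupling partner + double product <-> triple product; gas <-> coupling partner
- "hardly changes" means that all values lie within two and a half points (for a concentration: within two and a half percent of the largest)

1. share of double product in all that became double product or triple product for Wednesday's, Sunday's, Friday's, in this order
2. how the row runs (rises, then falls / rises all the way / falls, then rises / falls all the way / hardly changes)

From 12.0 min to 15.0 min the autumn run forms triple product at 0.0275 /min per unit of double product standing, a pseudo-first-order rate. From 15.0 min to 25.0 min this falls to 0.0197 /min, a factor of 0.716. That reading is rough, since a scatter of 1 percentage point sits on a rise of 1.9 points. I read the slowing as triple product falling back, and it grows as triple product gathers.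

Multiplying the later rate by the asked 2.0 h gives the turnover count, the number of lifetimes double product has before the run ends: 2.36. Unopposed, that many turnovers would leave a share of 9.44%, but I expect the accumulating slowing to bring the net rate to zero first, which is thermodynamic rather than kinetic control.

Between 15.0 min and 25.0 min the autumn run makes double plus triple product at 0.0372 M/min, as read. At that rate Friday's flask, the largest charge, is worked through in 80.7 min, less than 2.0 h, so I expect a flat row.

My count gives no height for the row, and the forecast says 60%, 60%, 61%, hardly changes: “all three runs end with substrate consumed and partner back near saturation”.

The flasks give 52.1%, 52.3%, 52.8%: hardly changes.

    substrate + coupling partner → single product (k = 0.00730 /M/s)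
    coupling partner + single product → double product (k = 0.00860 /M/s)
    coupling partner + double product ⇌ triple product (K = 4.70 /M, k = 0.00240 /M/s)
    gas ⇌ coupling partner, rate k4*(csat - [coupling partner]) (kL = 0.0310 /s)

The falling back of triple product to double product and coupling partner is the main reason for the height of this row. With that falling back of triple product removed, the share in Wednesday's flask drops from 52.1% to 8.63%, against the 9.44% reckoned from my count of 2.36 for an unopposed step. With the same falling back of triple product removed, the share in Friday's flask drops from 52.8% to 12.7%, which corresponds to a count of 2.06.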